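Everything rests on cutting rings B and C of the pterocarpan at C11a–O11, C6a–C11a and O5–C6 at once. The route exploits that O5, C4a, C11b and C11a make up a latent ortho-quinone methide of ring A, while the C6a=C6 unit can sit on ring D, three atoms from C11a through O11. A ring A/E salicylaldehyde (formyl carbon = C11a) and a ring D phenol with an ortho (E)-2-(phenylsulfanyl)vinyl group are condensed by a chiral phosphoric acid; the aryloxy quinone methide then closes both rings in a tethered hetero-Diels–Alder reaction and sets the cis C6a/C11a pair. Radical desulfurisation at C6 and debenzylation complete the synthesis.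

Key step: step 5

Assumption: pterocarpan numbering is used for the pentacycle (ring A = C1–C4, C4a, C11b; ring B = O5, C6, C6a, C11a, C11b, C4a; ring C = C6a, C6b, C10a, O11, C11a; ring D = C6b–C10a; ring E = the 2,2-dimethyldihydropyran fused at C1–C2, oxygen on C1); the target is then (6aS,11aS).
Assumption: the sense of induction of the phosphoric acid cannot be derived with certainty; (R)-TRIP, (R)-3,3'-bis(2,4,6-triisopropylphenyl)-1,1'-binaphthyl-2,2'-diyl hydrogen phosphate, is written, and its mirror image is to be used if it delivers the antipode.

Step 1
Reactants: 1 2,4,6-trihydroxybenzaldehyde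
Product: 2 4-(benzyloxy)-2,6-dihydroxybenzaldehyde
Conditions: BnBr (1.0 equiv), NaHCO3 (1.1 equiv), DMF, 40 °C
Reagents that add atoms: benzyl bromide, BrCc1ccccc1
Why: Williamson etherification under weak-base control, in which the 4-hydroxyl, para to the formyl group and the most acidic of the three, is ionised and O-benzylated in the dipolar aprotic solvent while the ortho hydroxyls stay protonated and hydrogen-bonded to the carbonyl group.

Step 2
Reactants: 2 4-(benzyloxy)-2,6-dihydroxybenzaldehyde; 3 1-bromo-3-methylbut-2-ene (prenyl bromide)
Product: 4 4-(benzyloxy)-2,6-dihydroxy-3-(3-methylbut-2-en-1-yl)benzaldehyde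
Conditions: KOH (1.1 equiv), H2O, 0 °C → rt
Reagents that add atoms: none
Why: C-alkylation of an ambident phenoxide (C-prenylation of an acylphloroglucinol), in which water shields the phenoxide oxygens by hydrogen bonding and steers the soft allylic bromide to the ring carbon flanked by two oxygens, C3 and C5 being equivalent so that mono-alkylation can give only one isomer.

Step 3
Reactants: 4 4-(benzyloxy)-2,6-dihydroxy-3-(3-methylbut-2-en-1-yl)benzaldehyde
Product: 5 5-(benzyloxy)-7-hydroxy-2,2-dimethyl-3,4-dihydro-2H-chromene-8-carbaldehyde
Conditions: Amberlyst 15, PhMe, 60 °C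
Reagents that add atoms: none
Why: Acid-catalysed intramolecular hydroalkoxylation of an ortho-prenylphenol, in which Markovnikov protonation gives the tertiary cation that only the neighbouring free 2-hydroxyl can trap (the other neighbour is the benzyl ether), so the chroman closes with its oxygen next to the formyl-bearing carbon.

Step 4
Reactants: 6 2-hydroxy-4-methoxybenzaldehyde; 7 diethyl [(phenylsulfanyl)methyl]phosphonate
Product: 8 5-methoxy-2-[(E)-2-(phenylsulfanyl)ethenyl]phenol
Conditions: NaH (2.3 equiv), THF, 0 → 50 °C; then aq. NH4Cl
Reagents that add atoms: none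
Why: Horner–Wadsworth–Emmons olefination, in which one equivalent of base makes the phenoxide, the sulfur-stabilised phosphonate carbanion adds reversibly to the aldehyde and collapses to the aryl-conjugated vinyl sulfide with the E geometry usual for aryl aldehydes, and the buffered quench avoids acid that would cyclise the product.

Step 5
Reactants: 5 5-(benzyloxy)-7-hydroxy-2,2-dimethyl-3,4-dihydro-2H-chromene-8-carbaldehyde; 8 5-methoxy-2-[(E)-2-(phenylsulfanyl)ethenyl]phenol
Product: 11 3-O-benzyl-6-(phenylsulfanyl) derivative of the target (cis-fused; 11aS; C6a spatially as in the target; C6 both epimers), via hemiacetal 9 (not isolated), via aryloxy ortho-quinone methide 10 (not isolated)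
Conditions: (R)-TRIP (10 mol%), 5 Å MS, PhMe (0.3 M), 5 in 1.5-fold excess, 0 °C → rt
Reagents that add atoms: none
Why: Proposed new method: the phosphoric acid should turn hemiacetal 9 into the ion-paired ortho-quinone methide 10 with O11 on its methide carbon, whose C11a is attacked by C6a (the vinyl sulfide carbon beta to sulfur) while O5 captures the thionium carbon C6, in a concerted asynchronous or stepwise [4+2] event; if C6a–C11a bonding from the acid-activated aldehyde comes first, O5 closure and later ionisation at C11a lead to the same product. The closest known reaction types are the chiral phosphoric acid catalysed hetero-Diels–Alder reactions of ortho-quinone methides with vinyl sulfides or enol ethers and the acid-promoted formation of 2,4-dialkoxychromans from salicylaldehyde acetals and enol ethers; new are the aryloxy group on the methide carbon and the intramolecular delivery of the dienophile. Ring C closes 5-exo (C6a onto C11a) and ring B 6-exo (O5 onto the thionium carbon C6), together the fused mode of an intramolecular Diels–Alder reaction. C11a and C6a are forced cis by the three-atom O11–C10a–C6b tether and their absolute configuration should be set by the chiral phosphate held on O5 of the quinone methide, which shields one face of C11a; C6 is left as an epimer mixture that step 6 erases. The step needs the fused (C11a–C6a and O5–C6) over the bridged (C11a–C6 and O5–C6a) pairing, secured by the sulfur donor on C6 and the short tether, and it needs condensation to outrun acid cyclisation of 8 onto its own vinyl sulfide, favoured by the excess of 5 at high concentration, the mild acid and the sieves.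

Step 6
Reactants: 11 3-O-benzyl-6-(phenylsulfanyl) derivative of the target
Product: 12 3-O-benzyl ether of the target, (6aS,11aS)
Conditions: Bu3SnH (2 equiv), AIBN (0.2 equiv), PhMe, 100 °C
Reagents that add atoms: none
Why: Radical chain desulfurisation of an O,S-acetal, in which the stannyl radical takes the phenylsulfanyl group and the oxygen-stabilised C6 radical abstracts hydrogen from Bu3SnH, so both C6 epimers converge on the methylene group and C6a and C11a are not touched.

Step 7
Reactants: 12 3-O-benzyl ether of the target
Product: 13 target, (6aS,11aS)-9-methoxypterocarpan-3-ol with ring E fused at C1–C2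
Conditions: H2 (1 atm), Pd/C (10%), EtOAc, rt
Reagents that add atoms: none
Why: Catalytic hydrogenolysis of an aryl benzyl ether, which in neutral ethyl acetate at 1 atm should be cleaved well before the ring-bound benzylic C11a–O11 bond (that cleavage calls for acid or prolonged reaction), so the reaction is stopped at full conversion and no stereocentre is affected.

Compound list
1 | 2,4,6-trihydroxybenzaldehyde | O=Cc1c(O)cc(O)cc1O | starting material
2 | 4-(benzyloxy)-2,6-dihydroxybenzaldehyde | O=Cc1c(O)cc(OCc2ccccc2)cc1O | intermediate
3 | 1-bromo-3-methylbut-2-ene (prenyl bromide) | CC(C)=CCBr | starting material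
4 | 4-(benzyloxy)-2,6-dihydroxy-3-(3-methylbut-2-en-1-yl)benzaldehyde | O=Cc1c(O)cc(OCc2ccccc2)c(CC=C(C)C)c1O | intermediate
5 | 5-(benzyloxy)-7-hydroxy-2,2-dimethyl-3,4-dihydro-2H-chromene-8-carbaldehyde | CC1(C)CCc2c(OCc3ccccc3)cc(O)c(C=O)c2O1 | intermediate
6 | 2-hydroxy-4-methoxybenzaldehyde | COc1ccc(C=O)c(O)c1 | starting material
7 | diethyl [(phenylsulfanyl)methyl]phosphonate | CCOP(=O)(CSc1ccccc1)OCC | starting material
8 | 5-methoxy-2-[(E)-2-(phenylsulfanyl)ethenyl]phenol | COc1ccc(/C=C/Sc2ccccc2)c(O)c1 | intermediate
9 | hemiacetal (not isolated): [5-(benzyloxy)-7-hydroxy-2,2-dimethylchroman-8-yl]{5-methoxy-2-[(E)-2-(phenylsulfanyl)ethenyl]phenoxy}methanol | COc1ccc(/C=C/Sc2ccccc2)c(OC(O)c2c(O)cc(OCc3ccccc3)c3CCC(C)(C)Oc23)c1 | intermediate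
10 | aryloxy ortho-quinone methide (not isolated): 5-(benzyloxy)-8-({5-methoxy-2-[(E)-2-(phenylsulfanyl)ethenyl]phenoxy}methylidene)-2,2-dimethyl-3,4-dihydro-2H-chromen-7(8H)-one | COc1ccc(/C=C/Sc2ccccc2)c(OC=C2C(=O)C=C(OCc3ccccc3)C3=C2OC(C)(C)CC3)c1 | intermediate
11 | 3-O-benzyl-6-(phenylsulfanyl) derivative of 13: cis-fused, 11aS, C6a spatially as in 13 (formally 6aR because the sulfur-bearing C6 gains priority), C6 both epimers | COc1ccc2c(c1)O[C@@H]1c3c(cc(OCc5ccccc5)c4c3OC(C)(C)CC4)OC(Sc5ccccc5)[C@H]21 | intermediate
12 | 3-O-benzyl ether of 13, (6aS,11aS), H-6a and H-11a cis | COc1ccc2c(c1)O[C@@H]1c3c(cc(OCc5ccccc5)c4c3OC(C)(C)CC4)OC[C@H]21 | intermediate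
13 | (6aS,11aS)-9-methoxypterocarpan-3-ol carrying ring E, a 2,2-dimethyl-3,4-dihydro-2H-pyran fused at C1–C2 (ring oxygen on C1, CH2 on C2); H-6a and H-11a cis | COc1ccc2c(c1)O[C@@H]1c3c(cc(O)c4c3OC(C)(C)CC4)OC[C@H]21 | target

Total step count: 7. Longest linear sequence: 6 steps (steps 1, 2, 3, 5, 6, 7); step 4 is the one-step side branch.

Steps most likely to fail

1. Step 5 (proposed new method). Several processes may interfere:
- acid cyclisation of the phenol partner onto its own vinyl sulfide, followed by loss of thiophenol;
- C-alkylation of the electron-rich ring D by the ring A cation;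
- the bridged pairing;
- poor facial discrimination within the ion pair;
- loss of thiophenol from the O,S-acetal, which would scramble C6a.

Fallback with known chemistry, setting out from 5: treatment of 5 with vinyltriphenylphosphonium bromide and NaH in THF (Schweizer reaction: oxa-Michael addition, then intramolecular Wittig reaction) should give 5-(benzyloxy)-2,2-dimethyl-3,4-dihydro-2H,8H-pyrano[2,3-f]chromene F1. Heck oxyarylation of this 2H-chromene with 2-iodo-5-methoxyphenol (Pd(OAc)2, Ag2CO3, acetone, reflux) delivers the aryl group to C6a and the phenol oxygen to C11a and should give the cis-fused benzyl ether as a racemate. Preparative chromatography on a chiral stationary phase then separates 12 from its mirror image, the (6aR,11aR)-enantiomer of 12 F2. The route is rejoined at 12 and step 7 follows.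

2. Step 2. O-Alkylation and double alkylation of the ambident phenoxide may outweigh mono-C-prenylation.

Fallback, setting out from 2: heating 2 with 3-methylbut-2-enal and catalytic ethylenediammonium diacetate in toluene (aldol-type C-alkylation, dehydration, oxa-6π electrocyclisation) should give 5-(benzyloxy)-7-hydroxy-2,2-dimethyl-2H-chromene-8-carbaldehyde F3. This is the only regioisomer possible, because only the free ortho hydroxyl can close the ring. Hydrogenation of its C3=C4 bond (H2, Pd/C poisoned with Ph2S, EtOAc, rt), which spares the aryl benzyl ether and the aldehyde, rejoins the route at 5 and replaces steps 2 and 3.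

3. Step 6. Slow homolytic C–S cleavage may stall the radical chain, and prolonged heating may cause thermal loss of thiophenol from the O,S-acetal.

Fallback, setting out from 11: non-chain reductive desulfurisation on nickel boride (Ni2B made in the flask from NiCl2·6H2O and NaBH4, MeOH–THF, 0 °C), which leaves aryl benzyl ethers intact, should give 12 directly. The route is rejoined at 12 and no new compound is made.

Further compounds
F1 | step 5 | 5-(benzyloxy)-2,2-dimethyl-3,4-dihydro-2H,8H-pyrano[2,3-f]chromene | CC1(C)CCc2c(OCc3ccccc3)cc3OCC=Cc3c2O1
F2 | step 5 | (6aR,11aR)-enantiomer of 12 | COc1ccc2c(c1)O[C@H]1c3c(cc(OCc5ccccc5)c4c3OC(C)(C)CC4)OC[C@@H]21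
F3 | step 2 | 5-(benzyloxy)-7-hydroxy-2,2-dimethyl-2H-chromene-8-carbaldehyde | CC1(C)C=Cc2c(OCc3ccccc3)cc(O)c(C=O)c2O1
F0 | step 6 | none | none
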